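At early times cedar and alder hold the same trace of target, 0.500% of the charge, but cedar has its whole charge of substrate in the flask from the start, while alder has none until the feed begins. In both, substrate that meets target becomes more target, which then starts to drain into the isomer of the product. The two part over when that target is born.

| flask | substrate | target | remark | time |
|---|---|---|---|---|
| maple | 0.20 M | 1.00 mM | a single well-mixed tank run continuously and read at steady state, 4.0 min in it on average |  |
| elm | 0.20 M | 1.00 mM | plug flow through a tube for 4.0 min, no back-mixing | 4.0 min |
| cedar | 0.20 M | 1.00 mM | everything together in a closed stirred flask, run for 4.0 min | 4.0 min |
| alder | 0.20 M (fed, over 3.20 min) | 1.00 mM | all but substrate at the start; substrate goes in evenly over 3.20 min, the run ends at 4.0 min | 4.0 min |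

1. the set-up with the highest amount of target at the outlet or at the end, in percent of the substrate put in ("none" if the first two lie within 2 percentage points) (maple / elm / cedar / alder / none)
2. amount of target at the outlet or at the end, in percent of the substrate put in, maple
3. amount of target at the outlet or at the end, in percent of the substrate put in, elm
4. amount of target at the outlet or at the end, in percent of the substrate put in, cedar
5. amount of target at the outlet or at the end, in percent of the substrate put in, alder

- percentages count the substrate that a species holds: one side product counts as two
- the stated concentrations are those of everything mixed, before any reaction; amounts are the same in each set-up
- the feed brings no volume worth counting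
- run time (elm): 4.0 min

    substrate + target → 2 target (k1 = 370 M⁻¹ min⁻¹)
    substrate → target (k2 = 0.0021 min⁻¹)
    target ⇌ isomer of the product (K3 = 96, k3 = 0.25 min⁻¹)
    substrate + target → side product (k4 = 0.084 M⁻¹ min⁻¹)

In cedar, multiplying from the trace to the whole charge at the starting rate takes about 0.0716 min, far shorter than the run. I dropped the side step, whose selectivity factor against the autocatalytic step is 2.27 × 10⁻⁴. I also dropped the uncatalysed step, far slower than the autocatalytic one even at the start, and the way back from the isomer, far slower than the way there. That left one loss, target draining at 0.25 min⁻¹.

The quantity I carried is the mean exposure of alder: the average time a piece of its charge spends as target before the end, 2.40 min, the run less half the dosing time, taking the dose as used on arrival. Cedar's mean exposure is 3.93 min, which leaves 37.5% as target, and elm, a plug ageing along a tube, keeps the same clock and the same figure.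

For alder, putting the mean into the decay curve gives 54.9%, but the curve bows. The mean of its two ends, first parcel and last, is 59.3%, and a bowed curve averages about a third of the way from middle to ends, so I said 56.4%. Maple's parcels leave at every age around 4.0 min on average, and its tank balance gives 50.0%, more than cedar. My pick was alder.

The forecast named alder, with 50.2% for maple, 37.9% for elm, 37.9% for cedar and 57.3% for alder, whose “target is made later and so has less time to isomerise”. It stood slightly above me for cedar and for alder.

The simulation gave alder as best, with 50.2% for maple, 37.9% for elm, 37.9% for cedar and 57.5% for alder.

Alder had not come to rest at 4.0 min: it held 57.5% as target and 42.9% as isomer of the product, a ratio far below 96. A dose over a tenth of the run, reckoned by exposure, leaves 38.7%; that run gave 39.8%. Left until 40.0 min, alder's mean exposure grows to 38.4 min, and the drain alone leaves 0.00677%, less than the equilibrium share of 1.03%. Alder then held 1.04% as target.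

Its constants are invented; the run is a simulation.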